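**Strategy.** Everything rests on disconnecting the bond between the vinylic CH (C2') of the side chain and the benzylic CH2 (C1') on the quinone ring. One operation, zirconium-catalysed methylalumination of a terminal alkyne followed by palladium-catalysed coupling of the alkenylalane with a benzylic bromide, adds the C3' methyl group, fixes the E geometry of C2'=C3' and joins the halves. It exploits the E-trisubstituted olefin lying one CH2 from the six-membered ring and homoallylic to the C5' oxygen. The precursor is a methyl-less homopropargylic diol carrying both ketones as carbinols. Its cyclopentane with two cis quaternary carbons comes from a meso bicyclo[3.3.0]octanone, desymmetrised by a chiral base and opened by Baeyer–Villiger oxidation.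

Key step: step 9

Assumption (sense of induction): the bis(1-phenylethyl)amine enantiomer used is taken to be the one whose lithium amide removes a proton from the α-CH2 next to the bridgehead that becomes the acyl-bearing ring carbon; the two enantiomers are equally available.

Assumption (transient stereocentres): the α-carbon, carbinol and lactol centres that end as C=O are carried as epimer mixtures and are drawn without configuration.

**Step 1**
Reactants: 1 cis-1,5-dimethylbicyclo[3.3.0]octane-3,7-dione
Product: 2 cis-1,5-dimethylbicyclo[3.3.0]octane-3,7-dione mono(2,2-dimethylpropane-1,3-diyl) ketal (meso)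
Conditions: 2,2-dimethylpropane-1,3-diol (1.0 equiv), p-TsOH (cat.), toluene, reflux, Dean–Stark
Reagents that add atoms: 2,2-dimethylpropane-1,3-diol, OCC(C)(C)CO
Why: Acid-catalysed ketalisation with one equivalent of diol should give mainly the monoketal of the symmetric dione (dione and bisketal can be separated and recycled), so that the two cyclopentanone rings become different while the molecule stays meso.

**Step 2**
Reactants: 2 monoketal
Product: 5 cis-1,5-dimethylbicyclo[3.3.0]octan-3-one (meso), via hydrazone 3 (not isolated), via deoxygenated ketal 4 (not isolated)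
Conditions: N2H4·H2O, KOH, diethylene glycol, 130 → 200 °C; then 2 M HCl, THF, rt
Reagents that add atoms: water, O
Why: Wolff–Kishner reduction (Huang-Minlon variant) removes the free ketone under basic conditions that the ketal tolerates, and acid hydrolysis of the crude ketal then frees the remaining carbonyl group.

**Step 3**
Reactants: 5 meso ketone; 6 prenyl bromide (1-bromo-3-methylbut-2-ene)
Product: 8 (1S,5R)-1,5-dimethyl-2-(3-methylbut-2-en-1-yl)bicyclo[3.3.0]octan-3-one, via lithium enolate 7 (not isolated)
Conditions: the C2-symmetric bis(1-phenylethyl)amine enantiomer that delivers the (1S,5R) product, n-BuLi, LiCl, THF, −78 °C; 5, −78 °C; then 6, DMPU, −78 → −30 °C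
Reagents that add atoms: none
Why: Enantioselective deprotonation of a meso cis-bicyclo[3.3.0]octan-3-one by a chiral lithium amide distinguishes the two enantiotopic α-CH2 groups and thereby fixes the absolute configuration of both quaternary carbons, and SN2 alkylation of the enolate by the allylic bromide gives the linear prenyl connectivity.

**Step 4**
Reactants: 8 α-prenyl ketone
Product: 9 (4aR,7aR)-4a,7a-dimethyl-1-(3-methylbut-2-en-1-yl)hexahydrocyclopenta[c]pyran-3(1H)-one (cis-fused δ-lactone)
Conditions: Me3SiOOSiMe3 (1.5 equiv), TMSOTf (10 mol %), CH2Cl2, −40 → −20 °C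
Reagents that add atoms: bis(trimethylsilyl) peroxide, C[Si](C)(C)OO[Si](C)(C)C
Why: Baeyer–Villiger oxidation with bis(trimethylsilyl) peroxide under TMSOTf catalysis is known to leave C=C bonds untouched, and the secondary C2 migrates with retention in preference to the C4 methylene, which places oxygen on the carbon that becomes the hindered ketone.

**Step 5**
Reactants: 9 lactone
Product: 10 (4aR,7aR)-4a,7a-dimethyl-1-(3-methylbut-2-en-1-yl)octahydrocyclopenta[c]pyran-3-ol (lactol)
Conditions: i-Bu2AlH (1.1 equiv), CH2Cl2, −78 °C; aq. potassium sodium tartrate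
Reagents that add atoms: none
Why: Partial reduction of a δ-lactone by i-Bu2AlH at low temperature stops at the aluminium hemiacetal, which gives the lactol on work-up.

**Step 6**
Reactants: 10 lactol; 11 propargyl bromide (3-bromoprop-1-yne)
Product: 12 1-[(1R,2R)-2-(1-hydroxy-4-methylpent-3-en-1-yl)-1,2-dimethylcyclopentyl]pent-4-yn-2-ol
Conditions: 11, activated Zn dust, THF–sat. aq. NH4Cl, 0 °C → rt
Reagents that add atoms: none
Why: In this zinc-mediated Barbier propargylation the lactol reacts through its open hydroxy aldehyde form and the allenylzinc species adds by SE2' to give the homopropargylic alcohol, whose new carbinol centre is later oxidised away.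

**Step 7**
Reactants: 13 2,6-dimethylhydroquinone (2,6-dimethylbenzene-1,4-diol)
Product: 14 2,6-dimethyl-1,4-phenylene diacetate
Conditions: Ac2O, pyridine, DMAP (cat.), rt
Reagents that add atoms: acetic anhydride, CC(=O)OC(C)=O
Why: Acetylation of both phenolic hydroxyls masks the hydroquinone against oxidation and makes the ring too electron-poor for ionic ring bromination in the next step.

**Step 8**
Reactants: 14 diacetate
Product: 15 2-(bromomethyl)-6-methyl-1,4-phenylene diacetate
Conditions: NBS (1.0 equiv), AIBN (cat.), PhCF3, reflux
Reagents that add atoms: N-bromosuccinimide, O=C1CCC(=O)N1Br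
Why: In this Wohl–Ziegler bromination the radical chain abstracts a benzylic hydrogen of the deactivated arene, the two methyl groups are equivalent by symmetry, and one equivalent of NBS should hold the reaction at the monobromide.

**Step 9**
Reactants: 12 homopropargylic diol; 15 benzylic bromide
Product: 18 2-[(2E)-5-hydroxy-6-[(1R,2R)-2-(1-hydroxy-4-methylpent-3-en-1-yl)-1,2-dimethylcyclopentyl]-3-methylhex-2-en-1-yl]-6-methylbenzene-1,4-diol, via alkenylalane 16 (not isolated), via coupled diacetate 17 (not isolated)
Conditions: Me3Al (5 equiv), Cp2ZrCl2 (0.5 equiv), CH2Cl2, 0 °C → rt; volatiles removed in vacuo; 15, Pd(PPh3)4 (5 mol %), THF, rt; then LiAlH4, 0 °C; aq. potassium sodium tartrate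
Reagents that add atoms: trimethylaluminium, C[Al](C)C
Why: Me3Al first converts both hydroxyl groups into dimethylaluminium alkoxides, and the Cp2ZrCl2/Me3Al pair then adds methyl and aluminium syn across the terminal alkyne with methyl on the internal carbon (Negishi zirconium-catalysed carboalumination) to give the (E)-alkenylalane 16. Zerovalent palladium inserts into the benzylic C–Br bond of 15, the alkenyl group passes from aluminium to palladium with retention, and reductive elimination forms the bond between the vinylic CH and the benzylic CH2; the closest known reaction type is the palladium- or nickel-catalysed coupling of (E)-2-methylalk-1-enylalanes with benzylic halides that is used for polyprenylated quinones. No ring is closed and no stereocentre is created; the only new stereochemical element is the E-trisubstituted double bond, which is controlled by the syn addition and by retention in the coupling. The step needs methyl delivery to the internal alkyne carbon (secured by the terminal alkyne), reaction at the alkyne and not at the prenyl double bond (trisubstituted olefins are inert to carboalumination) and transfer of alkenyl rather than methyl from aluminium (inherent in the palladium-catalysed transmetalation). Holding both future ketones as alkoxides leaves nothing in fragment 1 that Me3Al could attack, removal of excess Me3Al before 15 is added spares the aryl acetates, and working at or below room temperature avoids the chelation-driven E-to-Z isomerisation that homopropargylic alkoxides show on heating. LiAlH4 added to the same flask then cleaves both aryl acetates, together with any acetyl group that has wandered to an alkoxide, so that the hydroquinone diol should be obtained directly.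

**Step 10**
Reactants: 18 hydroquinone diol
Product: 19 2-[(2E)-6-[(1R,2R)-1,2-dimethyl-2-(4-methylpent-3-enoyl)cyclopentyl]-3-methyl-5-oxohex-2-en-1-yl]-6-methylcyclohexa-2,5-diene-1,4-dione (target)
Conditions: Dess–Martin periodinane (4 equiv), NaHCO3, CH2Cl2, 0 °C → rt
Reagents that add atoms: none
Why: Dess–Martin oxidation should convert both secondary carbinols into ketones under buffered neutral conditions that do not move the β,γ-double bonds into conjugation, and the same hypervalent iodine reagent dehydrogenates the hydroquinone to the 1,4-benzoquinone, so that one operation erases all undefined carbinol centres.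

**Compound list**
1 | cis-1,5-dimethylbicyclo[3.3.0]octane-3,7-dione | C1[C@]2(C)CC(=O)C[C@]2(C)CC1=O | starting material
2 | mono(2,2-dimethylpropane-1,3-diyl) ketal of 1 (meso) | C1[C@]2(C)CC3(OCC(C)(C)CO3)C[C@]2(C)CC1=O | intermediate
3 | hydrazone of 2 | C1[C@]2(C)CC3(OCC(C)(C)CO3)C[C@]2(C)CC1=NN | intermediate
4 | cis-1,5-dimethylbicyclo[3.3.0]octan-3-one 2,2-dimethylpropane-1,3-diyl ketal (meso) | C1[C@]2(C)CC3(OCC(C)(C)CO3)C[C@]2(C)CC1 | intermediate
5 | cis-1,5-dimethylbicyclo[3.3.0]octan-3-one (meso) | C1[C@]2(C)CCC[C@]2(C)CC1=O | intermediate
6 | prenyl bromide | CC(C)=CCBr | starting material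
7 | lithium (1S,5R)-1,5-dimethylbicyclo[3.3.0]oct-2-en-3-olate | [Li]OC1=C[C@]2(C)CCC[C@]2(C)C1 | intermediate
8 | (1S,5R)-1,5-dimethyl-2-(3-methylbut-2-en-1-yl)bicyclo[3.3.0]octan-3-one (C2 epimers) | CC(C)=CCC1[C@]2(C)CCC[C@]2(C)CC1=O | intermediate
9 | (4aR,7aR)-4a,7a-dimethyl-1-(3-methylbut-2-en-1-yl)hexahydrocyclopenta[c]pyran-3(1H)-one | CC(C)=CCC1[C@]2(C)CCC[C@]2(C)CC(=O)O1 | intermediate
10 | (4aR,7aR)-4a,7a-dimethyl-1-(3-methylbut-2-en-1-yl)octahydrocyclopenta[c]pyran-3-ol | CC(C)=CCC1[C@]2(C)CCC[C@]2(C)CC(O)O1 | intermediate
11 | propargyl bromide | BrCC#C | starting material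
12 | 1-[(1R,2R)-2-(1-hydroxy-4-methylpent-3-en-1-yl)-1,2-dimethylcyclopentyl]pent-4-yn-2-ol | CC(C)=CCC(O)[C@]1(C)CCC[C@]1(C)CC(O)CC#C | intermediate
13 | 2,6-dimethylhydroquinone | Cc1cc(O)cc(C)c1O | starting material
14 | 2,6-dimethyl-1,4-phenylene diacetate | CC(=O)Oc1cc(C)c(OC(C)=O)c(C)c1 | intermediate
15 | 2-(bromomethyl)-6-methyl-1,4-phenylene diacetate | CC(=O)Oc1cc(C)c(OC(C)=O)c(CBr)c1 | intermediate
16 | (E)-alkenyl(dimethyl)alane from 12, both hydroxyls as OAlMe2 | CC(C)=CCC(O[Al](C)C)[C@]1(C)CCC[C@]1(C)CC(O[Al](C)C)C/C(C)=C/[Al](C)C | intermediate
17 | coupled hydroquinone diacetate, both hydroxyls as OAlMe2 | CC(C)=CCC(O[Al](C)C)[C@]1(C)CCC[C@]1(C)CC(O[Al](C)C)C/C(C)=C/Cc1cc(OC(C)=O)cc(C)c1OC(C)=O | intermediate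
18 | 2-[(2E)-5-hydroxy-6-[(1R,2R)-2-(1-hydroxy-4-methylpent-3-en-1-yl)-1,2-dimethylcyclopentyl]-3-methylhex-2-en-1-yl]-6-methylbenzene-1,4-diol | CC(C)=CCC(O)[C@]1(C)CCC[C@]1(C)CC(O)C/C(C)=C/Cc1cc(O)cc(C)c1O | intermediate
19 | 2-[(2E)-6-[(1R,2R)-1,2-dimethyl-2-(4-methylpent-3-enoyl)cyclopentyl]-3-methyl-5-oxohex-2-en-1-yl]-6-methylcyclohexa-2,5-diene-1,4-dione | CC(C)=CCC(=O)[C@]1(C)CCC[C@]1(C)CC(=O)C/C(C)=C/CC1=CC(=O)C=C(C)C1=O | target

Total step count: 10. Longest linear sequence: 8 (steps 1–6, 9 and 10).

**Steps most likely to fail**

Step 4 (Baeyer–Villiger oxidation beside the prenyl double bond). The hindered cyclopentanone may react so slowly that oxidation or acid-induced reaction of the electron-rich trisubstituted olefin takes over. The fallback builds the trisubstituted olefin only after the oxidation. It sets out from 5, whose enolate 7 is alkylated with allyl bromide instead of 6 to give the 2-allyl ketone F1. A terminal olefin is a poor partner for peracids, so mCPBA/NaHCO3 should convert it into the allyl lactone F2. Cross-metathesis with 2-methylbut-2-ene (second-generation Grubbs catalyst) then installs the isopropylidene end and the route is rejoined at 9.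

Step 3 (desymmetrising alkylation). Proton exchange between enolate, amine and product may erode the enantiomeric purity. C-alkylation at the neopentyl α-carbon may also be slow enough for polyalkylation to compete. The fallback avoids enolate alkylation altogether.
- It sets out from 5. The same chiral amide is used with Me3SiCl present from the start, which traps the enolate at once as the trimethylsilyl enol ether F3.
- Ozonolysis (O3, then Me2S) cleaves the ring double bond to the aldehyde acid F4.
- The allylmetal prenylbarium chloride F5 is made from prenyl chloride and activated Ba (from BaI2 and lithium biphenylide). It reacts at its unsubstituted α-carbon and adds to the aldehyde to give the hydroxy acid F6.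
- F6 closes on acidic work-up, and the route is rejoined at 9 with steps 3 and 4 both bypassed.

Step 9 (carboalumination and coupling). Several processes may interfere:
- slow carboalumination because the two alkoxides tie up the Cp2ZrCl2-derived catalyst;
- loss of olefin geometry by chelation;
- early acyl transfer from the aryl acetates that unmasks a phenoxide next to the CH2Br group;
- homocoupling of the benzylic bromide.

The fallback reverses the polarity of the same bond formation and sets out from 12 and 15.
- The alane 16 is quenched with I2 to give the (E)-vinyl iodide F7, which can be purified to a single geometry.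
- Compound 15 is converted with Zn dust and LiCl into the benzylic zinc bromide F8.
- Negishi coupling with Pd(OAc)2/SPhos, which tolerates free hydroxyl groups, gives the diacetate diol F9.
- K2CO3 in degassed MeOH removes the acetates, and the route is rejoined at 18.

**Further compounds**
F1 | step 4 | (1S,5R)-2-allyl-1,5-dimethylbicyclo[3.3.0]octan-3-one | C=CCC1[C@]2(C)CCC[C@]2(C)CC1=O
F2 | step 4 | (4aR,7aR)-1-allyl-4a,7a-dimethylhexahydrocyclopenta[c]pyran-3(1H)-one | C=CCC1[C@]2(C)CCC[C@]2(C)CC(=O)O1
F3 | step 3 | (1S,5R)-1,5-dimethyl-3-(trimethylsilyloxy)bicyclo[3.3.0]oct-2-ene | C[Si](C)(C)OC1=C[C@]2(C)CCC[C@]2(C)C1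
F4 | step 3 | 2-[(1R,2R)-2-formyl-1,2-dimethylcyclopentyl]acetic acid | O=C[C@]1(C)CCC[C@]1(C)CC(=O)O
F5 | step 3 | prenylbarium chloride | CC(C)=CC[Ba]Cl
F6 | step 3 | 2-[(1R,2R)-2-(1-hydroxy-4-methylpent-3-en-1-yl)-1,2-dimethylcyclopentyl]acetic acid | CC(C)=CCC(O)[C@]1(C)CCC[C@]1(C)CC(=O)O
F7 | step 9 | (E)-1-[(1R,2R)-2-(1-hydroxy-4-methylpent-3-en-1-yl)-1,2-dimethylcyclopentyl]-5-iodo-4-methylpent-4-en-2-ol | CC(C)=CCC(O)[C@]1(C)CCC[C@]1(C)CC(O)C/C(C)=C/I
F8 | step 9 | (2,5-diacetoxy-3-methylbenzyl)zinc bromide | CC(=O)Oc1cc(C)c(OC(C)=O)c(C[Zn]Br)c1
F9 | step 9 | diacetate of 18 with free secondary hydroxyls | CC(C)=CCC(O)[C@]1(C)CCC[C@]1(C)CC(O)C/C(C)=C/Cc1cc(OC(C)=O)cc(C)c1OC(C)=O
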